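**Plan**

- Locants used below (eudesmane style): C1–C3 ring A CH2, C4 methylidene carbon, C5 ring-fusion CH, C6 carbinol, C7 isopropyl carbon, C8 CH2, C9 ester carbon, C10 quaternary carbon, C14 angular methyl.
- Retrosynthesis: cut the O9 acyl bond and trace C6–OH back to C6–B, then C4=CH2 back to C4=O, then cut C5–C10 and C6–C7 together (retro-Diels–Alder on ring B). The open triene is cut at C9–C10 (alkenyl + aldehyde) and C4–C5 (acetylide + aldehyde).
- Enabling feature: ring B (C5–C6–C7–C8–C9–C10) carries oxygen on C9 next to C10 and the future carbonyl C4 on C5. This is the retron of a 2-silyloxydiene C7=C8–C9=C10 adding to a C5=C6 enone whose ketone C4 lies in the C1–C4 tether.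
- Forward: a linear, achiral triene is assembled; rings A and B then form in one intramolecular Diels–Alder step; methylenation, C9 reduction, acylation and C–B oxidation finish the target.
- Stereochemistry: the C5/C6/C7/C10 relative configuration comes from the three alkene geometries of the triene, because a tether on the inside of C10 allows only one, cis-fused transition state. The absolute configuration comes from a chiral oxazaborolidine catalyst in the cycloaddition. C9 comes from a reagent-controlled CBS reduction, and C6–OH from stereoretentive C–B oxidation.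

Key step: step 8

Remark: the catalyst antipode in step 8 is assigned from the usual enone-binding model of cationic oxazaborolidines; this is the one assumption of the plan.

**Step 1**
Reactants: 1 hex-5-yn-1-ol
Product: 2 5-iodohex-5-en-1-ol
Conditions: NaI, TMSCl, H2O (0.5 equiv), MeCN, 0 °C → rt
Reagents that add atoms: sodium iodide, [Na+].[I-]
Why: Markovnikov hydroiodination of the terminal alkyne by HI made in situ should give the 2-iodo-1-alkene and leave the primary alcohol alone; no stereocenter is formed.

**Step 2**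
Reactants: 2 5-iodohex-5-en-1-ol
Product: 3 5-iodohex-5-enal
Conditions: Dess–Martin periodinane (DMP), NaHCO3, CH2Cl2, 0 °C → rt
Reagents that add atoms: none
Why: Dess–Martin oxidation under buffered, neutral conditions should stop at the aldehyde and leave the alkenyl iodide intact.

**Step 3**
Reactants: 3 5-iodohex-5-enal; 4 ethynylmagnesium bromide
Product: 5 7-iodooct-7-en-1-yn-3-ol (racemic)
Conditions: THF, −78 → 0 °C; aq. NH4Cl
Reagents that add atoms: none
Why: Grignard 1,2-addition of the acetylide to the aldehyde gives the propargylic alcohol; its configuration is irrelevant because C4 is oxidized in step 6.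

**Step 4**
Reactants: 5 7-iodooct-7-en-1-yn-3-ol; 6 (E)-4-methylpent-2-enal
Product: 7 (E)-11-methyl-7-methylidenedodec-9-en-1-yne-3,8-diol (mixture of diastereomers)
Conditions: CrCl2 (4 equiv), NiCl2 (1 mol %), DMF, rt
Reagents that add atoms: none
Why: Nozaki–Hiyama–Kishi coupling: the alkenylchromium species from the iodide adds 1,2 to the enal in the presence of the free hydroxyl and the terminal alkyne; the new carbinol is oxidized later, so no stereocontrol is needed.

**Step 5**
Reactants: 7 (E)-11-methyl-7-methylidenedodec-9-en-1-yne-3,8-diol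
Product: 8 (1E,9E)-11-methyl-7-methylidene-1-(4,4,5,5-tetramethyl-1,3,2-dioxaborolan-2-yl)dodeca-1,9-diene-3,8-diol (mixture of diastereomers)
Conditions: B2pin2 (1.1 equiv), CuCl (5 mol %), Xantphos (5 mol %), NaOtBu (10 mol %), MeOH (2 equiv), THF, rt
Reagents that add atoms: bis(pinacolato)diboron, CC1(C)OB(OC1(C)C)B1OC(C)(C)C(C)(C)O1
Why: copper-catalysed protoboration (formal anti-Markovnikov hydroboration): syn addition of Cu–Bpin with boron at the alkyne terminus, then protonolysis by methanol, should give the (E)-alkenylboronate and tolerate both hydroxyls.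

**Step 6**
Reactants: 8 boryl dienediol
Product: 9 (1E,9E)-11-methyl-7-methylidene-1-(4,4,5,5-tetramethyl-1,3,2-dioxaborolan-2-yl)dodeca-1,9-diene-3,8-dione
Conditions: DMP (3 equiv), NaHCO3, CH2Cl2, 0 °C; used at once
Reagents that add atoms: none
Why: double Dess–Martin oxidation of the two allylic carbinols should give the cross-conjugated dienone and the (E)-β-boryl enone in one operation.

**Step 7**
Reactants: 9 boryl dienedione
Product: 10 (1E,7E,9E)-7,11-dimethyl-1-(4,4,5,5-tetramethyl-1,3,2-dioxaborolan-2-yl)-8-[(triethylsilyl)oxy]dodeca-1,7,9-trien-3-one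
Conditions: Et3SiH (1.05 equiv), RhH(PPh3)4 (2 mol %), BHT, benzene, rt; filtered through neutral alumina, kept cold
Reagents that add atoms: triethylsilane, CC[SiH](CC)CC
Why: rhodium hydride-catalysed 1,4-hydrosilylation of an enone: hydride goes to the unhindered methylidene terminus C14 and silicon to O9 through the s-cis enone, so the new methyl ends up cis to OSi and the tether cis to C8 (the 7E enol ether), while the two β-substituted enones should react much more slowly.

**Step 8**
Reactants: 10 silyloxy triene
Product: 11 (4aR,7S,8S,8aR)-4a-methyl-7-(propan-2-yl)-8-(4,4,5,5-tetramethyl-1,3,2-dioxaborolan-2-yl)-5-[(triethylsilyl)oxy]-3,4,4a,7,8,8a-hexahydronaphthalen-1(2H)-one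
Conditions: (S)-3,3-diphenyl-1-(2-methylphenyl)tetrahydro-1H,3H-pyrrolo[1,2-c][1,3,2]oxazaborole (20 mol %), AlBr3 (16 mol %), CH2Cl2, −78 → −20 °C
Reagents that add atoms: none
Why: Proposed new method: the AlBr3-activated oxazaborolidine binds the C4 ketone of the (E)-β-boryl enone and the 2-silyloxydiene C7=C8–C9=C10 then adds across C5=C6 in one concerted, asynchronous [4+2] cycloaddition that forms C5–C10 and C6–C7 together; the closest known reaction types are the cationic oxazaborolidine-catalysed Diels–Alder reaction of acyclic enones with 2-silyloxydienes and the thermal type 1 intramolecular Diels–Alder reaction of deca-1,7,9-trien-3-ones, but a tether-bound boryl enone and a fully substituted diene terminus have not been used in the catalytic enantioselective variant. Ring B closes as the six-membered [4π+2π] ring, suprafacial on both partners, and ring A closes through the same C5–C10 bond across the four-carbon tether C1–C4 in the fused mode. C10 and C7 are set by the diene geometry (methyl and isopropyl both outside, hence cis), C5 and C6 by the (E)-dienophile (C4 and boron trans), and the two pairs are tied together because the tether sits inside on C10, so that only the transition state with C4 exo and the boryl group endo can be reached and the ring fusion must be cis with methyl, H5, boron and isopropyl on one face. The absolute sense is set by the catalyst, whose aryl group is expected to shield the Re face of C5 so that the diene adds to the Si face. The step needs enantiofacial control, secured by running below the temperature of the uncatalysed cyclization, and it needs the cycloaddition to outrun Mukaiyama–Michael attack and the [1,5]-hydrogen shift of the diene, which the vacant p orbital on boron (it makes C5 electrophilic towards the nucleophilic C10) and the low temperature should secure.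

**Step 9**
Reactants: 11 boryl octalone silyl enol ether
Product: 13 (3S,4S,4aS,8aR)-8a-methyl-5-methylidene-3-(propan-2-yl)-4-(4,4,5,5-tetramethyl-1,3,2-dioxaborolan-2-yl)octahydronaphthalen-1(2H)-one, via methylidene triethylsilyl enol ether 12 (not isolated)
Conditions: Cp2Ti(μ-Cl)(μ-CH2)AlMe2 (1.5 equiv), pyridine (cat.), THF/toluene, −40 → 0 °C; then 1 M HCl, THF, 0 °C
Reagents that add atoms: Tebbe reagent, C[Al-]1(C)C[Ti]([Cl+]1)(C1C=CC=C1)C1C=CC=C1
Why: Tebbe methylenation is non-basic, so the ketone next to the epimerizable C5–H should become the exocyclic methylidene without epimerization and without loss of the silyl enol ether, which dilute acid then hydrolyses to the C9 ketone (protonation at C8 creates no stereocenter).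

**Step 10**
Reactants: 13 boryl methylidene decalone
Product: 14 (1R,3S,4S,4aS,8aR)-8a-methyl-5-methylidene-3-(propan-2-yl)-4-(4,4,5,5-tetramethyl-1,3,2-dioxaborolan-2-yl)decahydronaphthalen-1-ol
Conditions: (S)-1-methyl-3,3-diphenyltetrahydro-1H,3H-pyrrolo[1,2-c][1,3,2]oxazaborole ((S)-Me-CBS, 1 equiv), catecholborane (2 equiv), toluene, −78 → −40 °C; MeOH
Reagents that add atoms: none
Why: Corey–Bakshi–Shibata reduction under reagent control: the ketone has a quaternary (large) and a CH2 (small) flank, so the (S)-catalyst should deliver hydride to the face that gives the (R)-carbinol at C9 (oxygen cis to the angular methyl), and catecholborane should leave the 1,1-disubstituted alkene and the boronate alone.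

**Step 11**
Reactants: 14 boryl decalinol; 15 4-methoxybenzoyl chloride
Product: 16 (1R,3S,4S,4aS,8aR)-8a-methyl-5-methylidene-3-(propan-2-yl)-4-(4,4,5,5-tetramethyl-1,3,2-dioxaborolan-2-yl)decahydronaphthalen-1-yl 4-methoxybenzoate
Conditions: DMAP (1.5 equiv), Et3N, CH2Cl2, 40 °C
Reagents that add atoms: none
Why: DMAP-catalysed acylation (nucleophilic catalysis) of the hindered secondary alcohol proceeds with retention at C9, and no other hydroxyl competes because O6 is still masked as boron.

**Step 12**
Reactants: 16 boryl anisoate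
Product: 17 (1R,3R,4S,4aS,8aR)-4-hydroxy-8a-methyl-5-methylidene-3-(propan-2-yl)decahydronaphthalen-1-yl 4-methoxybenzoate (CNP0107029.1)
Conditions: NaBO3·4H2O (5 equiv), THF/H2O (1:1), rt
Reagents that add atoms: sodium perborate, [Na+].[O-]OB=O
Why: oxidation of the secondary alkylboronate (1,2-migration of C6 from boron to oxygen with retention) should unveil the C6 hydroxyl cis to the isopropyl and methyl groups under conditions mild enough for the ester and the alkene.

**Compound list**

1 | hex-5-yn-1-ol | C#CCCCCO | starting material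
2 | 5-iodohex-5-en-1-ol | C=C(I)CCCCO | intermediate
3 | 5-iodohex-5-enal | C=C(I)CCCC=O | intermediate
4 | ethynylmagnesium bromide | C#C[Mg]Br | starting material
5 | 7-iodooct-7-en-1-yn-3-ol (racemic) | C#CC(O)CCCC(I)=C | intermediate
6 | (E)-4-methylpent-2-enal | CC(C)/C=C/C=O | starting material
7 | (E)-11-methyl-7-methylidenedodec-9-en-1-yne-3,8-diol (diastereomer mixture) | CC(C)/C=C/C(O)C(=C)CCCC(O)C#C | intermediate
8 | (1E,9E)-11-methyl-7-methylidene-1-(4,4,5,5-tetramethyl-1,3,2-dioxaborolan-2-yl)dodeca-1,9-diene-3,8-diol (diastereomer mixture) | CC(C)/C=C/C(O)C(=C)CCCC(O)/C=C/B1OC(C)(C)C(C)(C)O1 | intermediate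
9 | (1E,9E)-11-methyl-7-methylidene-1-(4,4,5,5-tetramethyl-1,3,2-dioxaborolan-2-yl)dodeca-1,9-diene-3,8-dione | CC(C)/C=C/C(=O)C(=C)CCCC(=O)/C=C/B1OC(C)(C)C(C)(C)O1 | intermediate
10 | (1E,7E,9E)-7,11-dimethyl-1-(4,4,5,5-tetramethyl-1,3,2-dioxaborolan-2-yl)-8-[(triethylsilyl)oxy]dodeca-1,7,9-trien-3-one | CC(C)/C=C/C(O[Si](CC)(CC)CC)=C(/C)CCCC(=O)/C=C/B1OC(C)(C)C(C)(C)O1 | intermediate
11 | (4aR,7S,8S,8aR)-4a-methyl-7-(propan-2-yl)-8-(4,4,5,5-tetramethyl-1,3,2-dioxaborolan-2-yl)-5-[(triethylsilyl)oxy]-3,4,4a,7,8,8a-hexahydronaphthalen-1(2H)-one | O=C1CCC[C@]2(C)[C@H]1[C@@H](B3OC(C)(C)C(C)(C)O3)[C@@H](C(C)C)C=C2O[Si](CC)(CC)CC | intermediate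
12 | triethyl{[(3S,4S,4aS,8aR)-8a-methyl-5-methylidene-3-(propan-2-yl)-4-(4,4,5,5-tetramethyl-1,3,2-dioxaborolan-2-yl)-3,4,4a,5,6,7,8,8a-octahydronaphthalen-1-yl]oxy}silane (not isolated) | C=C1CCC[C@]2(C)[C@H]1[C@@H](B3OC(C)(C)C(C)(C)O3)[C@@H](C(C)C)C=C2O[Si](CC)(CC)CC | intermediate
13 | (3S,4S,4aS,8aR)-8a-methyl-5-methylidene-3-(propan-2-yl)-4-(4,4,5,5-tetramethyl-1,3,2-dioxaborolan-2-yl)octahydronaphthalen-1(2H)-one | C=C1CCC[C@]2(C)[C@H]1[C@@H](B3OC(C)(C)C(C)(C)O3)[C@@H](C(C)C)CC2=O | intermediate
14 | (1R,3S,4S,4aS,8aR)-8a-methyl-5-methylidene-3-(propan-2-yl)-4-(4,4,5,5-tetramethyl-1,3,2-dioxaborolan-2-yl)decahydronaphthalen-1-ol | C=C1CCC[C@]2(C)[C@H]1[C@@H](B3OC(C)(C)C(C)(C)O3)[C@@H](C(C)C)C[C@H]2O | intermediate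
15 | 4-methoxybenzoyl chloride | COc1ccc(cc1)C(Cl)=O | starting material
16 | (1R,3S,4S,4aS,8aR)-8a-methyl-5-methylidene-3-(propan-2-yl)-4-(4,4,5,5-tetramethyl-1,3,2-dioxaborolan-2-yl)decahydronaphthalen-1-yl 4-methoxybenzoate | C=C1CCC[C@]2(C)[C@H]1[C@@H](B3OC(C)(C)C(C)(C)O3)[C@@H](C(C)C)C[C@H]2OC(=O)c1ccc(OC)cc1 | intermediate
17 | (1R,3R,4S,4aS,8aR)-4-hydroxy-8a-methyl-5-methylidene-3-(propan-2-yl)decahydronaphthalen-1-yl 4-methoxybenzoate | C=C1CCC[C@]2(C)[C@H]1[C@@H](O)[C@@H](C(C)C)C[C@H]2OC(=O)c1ccc(OC)cc1 | target

**Totals**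

Total step count: 12. Longest linear sequence: 12 steps (from 1).

**Steps most likely to fail**

Step 8 (Proposed new method). The catalyst may not differentiate the two faces of the enone well enough, or the acidic catalyst may strip the silyl enol ether before cyclization. If only the sense of induction is wrong, the (R)-catalyst is used instead. If catalysis fails altogether, the fallback sets out from 10 and uses known chemistry. The triene is cyclized thermally (toluene, BHT, 90 °C), which keeps the relative configuration fixed by the alkene geometries and should give 11 together with the mirror-image adduct F1. The conditions of step 9 then convert both, through 12 and the mirror-image enol ether F2 (not isolated), into 13 and the mirror-image ketone F3. The (S)-CBS reduction of step 10 then serves as a reagent-controlled divergent reduction of the racemate: both enantiomers should receive the (R)-carbinol, so 13 gives 14 and F3 gives the diastereomeric (1R)-alcohol F4. The two are separated by chromatography and the route is rejoined at 14.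

Step 7. Hydride may be delivered to the boryl enone or the alkenylboronate instead of the methylidene terminus, eroding the triene before it can cyclize. The fallback sets out from 8 and makes the dienol ether before the second enone exists. MnO2 (CH2Cl2, rt) should oxidize the doubly allylic C9 carbinol much faster than the carbinol next to the electron-poor alkenylboronate, giving hydroxy dienone F5. Acetylation (Ac2O, pyridine, 0 °C) gives acetate F6. The same RhH(PPh3)4/Et3SiH hydrosilylation, now facing a single enone system, gives silyl dienol ether acetate F7. iBu2AlH (CH2Cl2, −78 °C) removes the acetate to give allylic alcohol F8, and MnO2 oxidizes it to 10, where the route is rejoined.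

Step 10. Catalyst control may be overridden by the intrinsic facial bias of the hindered, neopentyl-type ketone, so that hydride arrives mainly from the wrong face. The fallback sets out from 13 and turns that bias to use. A bulky achiral hydride (LiBH(sBu)3, THF, −78 °C) is used to give the C9-epimeric alcohol F9 cleanly. The ester is then formed with inversion by a Mitsunobu reaction with 4-methoxybenzoic acid (PPh3, DIAD, toluene, 0 °C → rt), which gives 16 directly, where the route is rejoined.

**Further compounds**

F1 | step 8 | (4aS,7R,8R,8aS)-4a-methyl-7-(propan-2-yl)-8-(4,4,5,5-tetramethyl-1,3,2-dioxaborolan-2-yl)-5-[(triethylsilyl)oxy]-3,4,4a,7,8,8a-hexahydronaphthalen-1(2H)-one | O=C1CCC[C@@]2(C)[C@@H]1[C@H](B3OC(C)(C)C(C)(C)O3)[C@H](C(C)C)C=C2O[Si](CC)(CC)CC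
F2 | step 8 | triethyl{[(3R,4R,4aR,8aS)-8a-methyl-5-methylidene-3-(propan-2-yl)-4-(4,4,5,5-tetramethyl-1,3,2-dioxaborolan-2-yl)-3,4,4a,5,6,7,8,8a-octahydronaphthalen-1-yl]oxy}silane | C=C1CCC[C@@]2(C)[C@@H]1[C@H](B3OC(C)(C)C(C)(C)O3)[C@H](C(C)C)C=C2O[Si](CC)(CC)CC
F3 | step 8 | (3R,4R,4aR,8aS)-8a-methyl-5-methylidene-3-(propan-2-yl)-4-(4,4,5,5-tetramethyl-1,3,2-dioxaborolan-2-yl)octahydronaphthalen-1(2H)-one | C=C1CCC[C@@]2(C)[C@@H]1[C@H](B3OC(C)(C)C(C)(C)O3)[C@H](C(C)C)CC2=O
F4 | step 8 | (1R,3R,4R,4aR,8aS)-8a-methyl-5-methylidene-3-(propan-2-yl)-4-(4,4,5,5-tetramethyl-1,3,2-dioxaborolan-2-yl)decahydronaphthalen-1-ol | C=C1CCC[C@@]2(C)[C@@H]1[C@H](B3OC(C)(C)C(C)(C)O3)[C@H](C(C)C)C[C@H]2O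
F5 | step 7 | (1E,9E)-3-hydroxy-11-methyl-7-methylidene-1-(4,4,5,5-tetramethyl-1,3,2-dioxaborolan-2-yl)dodeca-1,9-dien-8-one | CC(C)/C=C/C(=O)C(=C)CCCC(O)/C=C/B1OC(C)(C)C(C)(C)O1
F6 | step 7 | (1E,9E)-11-methyl-7-methylidene-8-oxo-1-(4,4,5,5-tetramethyl-1,3,2-dioxaborolan-2-yl)dodeca-1,9-dien-3-yl acetate | CC(C)/C=C/C(=O)C(=C)CCCC(OC(C)=O)/C=C/B1OC(C)(C)C(C)(C)O1
F7 | step 7 | (1E,7E,9E)-7,11-dimethyl-1-(4,4,5,5-tetramethyl-1,3,2-dioxaborolan-2-yl)-8-[(triethylsilyl)oxy]dodeca-1,7,9-trien-3-yl acetate | CC(C)/C=C/C(O[Si](CC)(CC)CC)=C(/C)CCCC(OC(C)=O)/C=C/B1OC(C)(C)C(C)(C)O1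
F8 | step 7 | (1E,7E,9E)-7,11-dimethyl-1-(4,4,5,5-tetramethyl-1,3,2-dioxaborolan-2-yl)-8-[(triethylsilyl)oxy]dodeca-1,7,9-trien-3-ol | CC(C)/C=C/C(O[Si](CC)(CC)CC)=C(/C)CCCC(O)/C=C/B1OC(C)(C)C(C)(C)O1
F9 | step 10 | (1S,3S,4S,4aS,8aR)-8a-methyl-5-methylidene-3-(propan-2-yl)-4-(4,4,5,5-tetramethyl-1,3,2-dioxaborolan-2-yl)decahydronaphthalen-1-ol | C=C1CCC[C@]2(C)[C@H]1[C@@H](B3OC(C)(C)C(C)(C)O3)[C@@H](C(C)C)C[C@@H]2O
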